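## Retrosynthetic overview
1. 15 ⇒ 14: global desilylation with a non-basic fluoride source comes last, so C2 cannot epimerise.
2. 14 ⇒ 6 + 13: the C2''=C3'' olefin is made by cross-metathesis of a 6-allylflavanone with a chiral 1,1-disubstituted alkene.
3. 6 ⇒ 4 ⇒ 2 ⇒ 1: the key C6–C1'' bond comes from a Eu(III)-catalysed aromatic Claisen [3,3] shift of the 5-O-allyl ether. C4a is blocked, so only C6 can accept. C2 is bought in 1.
4. 13 ⇒ 10 ⇒ 7 + 8: C6'' is the bought centre of methyl (R)-glycidate. The ester becomes CMe2OH and then isopropenyl, and the epoxide CH2 becomes C5''.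
5. Rings: none is built. The chromanone and both arenes arrive intact in 1.

Assumption: 1 (natural 2S form) and 7 are bought as single enantiomers, and ee is checked by chiral HPLC after steps 3 and 8.

## Route

Step 1
Reactants: 1 (2S)-eriodictyol
Product: 2 (2S)-7,3',4'-tris-O-(tert-butyldimethylsilyl)eriodictyol (5-OH free)
Conditions: TBSCl (3.3 equiv), imidazole, DMF, 0 °C → rt
Reagents that add atoms: tert-butyldimethylsilyl chloride, CC(C)(C)[Si](C)(C)Cl
Why: Corey silylation takes the three unchelated phenols and leaves the 5-OH, which is hydrogen-bonded to C4=O, and the near-neutral medium avoids retro-oxa-Michael racemisation of the bought C2 centre.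

Step 2
Reactants: 2 (2S)-7,3',4'-tris-O-TBS-eriodictyol; 3 allyl alcohol
Product: 4 (2S)-5-O-allyl-7,3',4'-tris-O-TBS-eriodictyol
Conditions: PPh3, DIAD, THF, 0 °C → rt
Reagents that add atoms: none
Why: Mitsunobu etherification alkylates the only free (chelated) phenol with a primary alcohol under neutral conditions, as known for 5-OH flavanones, and leaves C2 untouched.

Step 3
Reactants: 4 (2S)-5-O-allyl-7,3',4'-tris-O-TBS-eriodictyol
Product: 6 (2S)-6-allyl-7,3',4'-tris-O-TBS-eriodictyol (5-OH free), via cyclohexadienone tautomer 5 (not isolated)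
Conditions: Eu(fod)3 (10 mol %), toluene, 100 °C
Reagents that add atoms: none
Why: In this Eu(III)-catalysed aromatic Claisen [3,3]-sigmatropic rearrangement, chelation at O4/O5 accelerates the shift, the only open ortho carbon is C6, and dienone 5 enolises to the phenol, so the C6–C1'' bond forms regiospecifically without base and C2 is unaffected.

Step 4
Reactants: 7 methyl (2R)-oxirane-2-carboxylate; 8 2-methylallylmagnesium chloride
Product: 10 (3R)-2,6-dimethylhept-6-ene-2,3-diol, via epoxy alcohol chloromagnesium salt 9 (not isolated)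
Conditions: MeMgCl (2.2 equiv), THF, −78 → −20 °C; then CuI (10 mol %), 8 (1.5 equiv), −30 → 0 °C; aq NH4Cl
Reagents that add atoms: methylmagnesium chloride, C[Mg]Cl
Why: Double Grignard addition to the ester is followed by Cu(I)-catalysed SN2 opening at the unsubstituted epoxide carbon, and no bond to the stereocentre is broken, so the bought (R) centre becomes C6''.

Step 5
Reactants: 10 (3R)-2,6-dimethylhept-6-ene-2,3-diol
Product: 11 (3R)-3-(tert-butyldimethylsilyloxy)-2,6-dimethylhept-6-en-2-ol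
Conditions: TBSCl (1.1 equiv), imidazole, DMF, rt
Reagents that add atoms: tert-butyldimethylsilyl chloride, CC(C)(C)[Si](C)(C)Cl
Why: Sterically controlled Corey silylation takes the secondary alcohol and leaves the tertiary one, with the configuration unchanged.

Step 6
Reactants: 11 (3R)-3-(tert-butyldimethylsilyloxy)-2,6-dimethylhept-6-en-2-ol
Product: 13 (3R)-3-(tert-butyldimethylsilyloxy)-2,6-dimethylhepta-1,6-diene, via chlorosulfite ester 12 (not isolated)
Conditions: SOCl2 (1.5 equiv), pyridine, 0 °C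
Reagents that add atoms: none
Why: E2 dehydration of the tertiary chlorosulfite removes one of six methyl hydrogens rather than the hindered, oxygen-deactivated C3–H, which gives the isopropenyl group and leaves the C3–O bond intact.

Step 7
Reactants: 6 (2S)-6-allyl-7,3',4'-tris-O-TBS-eriodictyol; 13 (3R)-3-(tert-butyldimethylsilyloxy)-2,6-dimethylhepta-1,6-diene
Product: 14 (2S)-6-[(2E,6R)-6-(tert-butyldimethylsilyloxy)-3,7-dimethylocta-2,7-dien-1-yl]-7,3',4'-tris-O-TBS-eriodictyol
Conditions: 13 (3 equiv), Hoveyda–Grubbs II (7.5 mol %), 1,4-benzoquinone (15 mol %), CH2Cl2, 40 °C; AgNO3–SiO2 chromatography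
Reagents that add atoms: none
Why: In this type I/type III olefin cross-metathesis the allyl group couples with the unhindered methallyl-type alkene of 13, the OTBS-flanked isopropenyl group is a spectator, the E isomer is favoured (about 3–4:1) and separated from Z, and no stereocentre is touched.

Step 8
Reactants: 14 tetra-TBS ether
Product: 15 (2S)-6-[(2E,6R)-6-hydroxy-3,7-dimethylocta-2,7-dien-1-yl]eriodictyol (target)
Conditions: HF·pyridine, pyridine/THF, 0 °C → rt, Ar
Reagents that add atoms: none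
Why: Buffered fluoride desilylation cleaves all four Si–O bonds without forming free phenoxide (no chalcone opening, C2 kept) and without acid strong enough to ionise the allylic alcohol or close a chroman ring.

## Compound list
1 | (2S)-eriodictyol | O=C1C[C@@H](c2ccc(O)c(O)c2)Oc2cc(O)cc(O)c12 | starting material
2 | (2S)-7,3',4'-tris-O-TBS-eriodictyol | O=C1C[C@@H](c2ccc(O[Si](C)(C)C(C)(C)C)c(O[Si](C)(C)C(C)(C)C)c2)Oc2cc(O[Si](C)(C)C(C)(C)C)cc(O)c12 | intermediate
3 | allyl alcohol | C=CCO | starting material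
4 | (2S)-5-O-allyl-7,3',4'-tris-O-TBS-eriodictyol | O=C1C[C@@H](c2ccc(O[Si](C)(C)C(C)(C)C)c(O[Si](C)(C)C(C)(C)C)c2)Oc2cc(O[Si](C)(C)C(C)(C)C)cc(OCC=C)c12 | intermediate
5 | 6-allyl-5-oxo cyclohexadienone tautomer (C6 sp3, configuration there undefined) | O=C1C[C@@H](c2ccc(O[Si](C)(C)C(C)(C)C)c(O[Si](C)(C)C(C)(C)C)c2)OC2=C1C(=O)C(CC=C)C(O[Si](C)(C)C(C)(C)C)=C2 | intermediate
6 | (2S)-6-allyl-7,3',4'-tris-O-TBS-eriodictyol | O=C1C[C@@H](c2ccc(O[Si](C)(C)C(C)(C)C)c(O[Si](C)(C)C(C)(C)C)c2)Oc2cc(O[Si](C)(C)C(C)(C)C)c(CC=C)c(O)c12 | intermediate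
7 | methyl (2R)-oxirane-2-carboxylate | COC(=O)[C@H]1CO1 | starting material
8 | 2-methylallylmagnesium chloride | C=C(C)C[Mg]Cl | starting material
9 | 2-[(2R)-oxiran-2-yl]propan-2-ol (present as ClMg alkoxide) | CC(C)(O)[C@H]1CO1 | intermediate
10 | (3R)-2,6-dimethylhept-6-ene-2,3-diol | CC(C)(O)[C@H](O)CCC(C)=C | intermediate
11 | (3R)-3-(TBSO)-2,6-dimethylhept-6-en-2-ol | CC(C)(O)[C@H](O[Si](C)(C)C(C)(C)C)CCC(C)=C | intermediate
12 | chlorosulfite ester of 11 | CC(C)(OS(=O)Cl)[C@H](O[Si](C)(C)C(C)(C)C)CCC(C)=C | intermediate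
13 | (3R)-3-(TBSO)-2,6-dimethylhepta-1,6-diene | C=C(C)[C@H](O[Si](C)(C)C(C)(C)C)CCC(C)=C | intermediate
14 | (2S)-6-[(2E,6R)-6-(TBSO)-3,7-dimethylocta-2,7-dienyl]-7,3',4'-tris-O-TBS-eriodictyol | C=C(C)[C@H](O[Si](C)(C)C(C)(C)C)CC/C(C)=C/Cc1c(O[Si](C)(C)C(C)(C)C)cc2c(c1O)C(=O)C[C@@H](c1ccc(O[Si](C)(C)C(C)(C)C)c(O[Si](C)(C)C(C)(C)C)c1)O2 | intermediate
15 | (2S)-6-[(2E,6R)-6-hydroxy-3,7-dimethylocta-2,7-dienyl]eriodictyol | C=C(C)[C@H](O)CC/C(C)=C/Cc1c(O)cc2c(c1O)C(=O)C[C@@H](c1ccc(O)c(O)c1)O2 | target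

## Step count and risks
Total steps: 8. Longest linear sequence: 5 (steps 1, 2, 3, 7, 8, or equally steps 4, 5, 6, 7, 8).

**Step 7 (cross-metathesis) is the most likely to fail.** Trisubstituted olefins from 1,1-disubstituted partners form with only modest E:Z and moderate conversion, and the isomers must be separated on a heavily silylated substrate. The fallback fixes the olefin geometry on the small side chain before it meets the flavanone. It sets out from 13 and 2 and comes back at 14.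
- OsO4 (cat.)/NaIO4/2,6-lutidine attacks the unhindered alkene of 13. It passes through (5R)-5-(tert-butyldimethylsilyloxy)-2,6-dimethylhept-6-ene-1,2-diol F1 (not isolated) and gives (5R)-5-(tert-butyldimethylsilyloxy)-6-methylhept-6-en-2-one F2.
- Horner–Wadsworth–Emmons olefination (triethyl phosphonoacetate, NaH), followed by silica removal of the minor Z ester, gives ethyl (2E,6R)-6-(tert-butyldimethylsilyloxy)-3,7-dimethylocta-2,7-dienoate F3.
- DIBAL-H reduction gives (2E,6R)-6-(tert-butyldimethylsilyloxy)-3,7-dimethylocta-2,7-dien-1-ol F4.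
- Mitsunobu coupling of F4 with 2 gives the (2S)-5-O-[(2E,6R)-6-(tert-butyldimethylsilyloxy)-3,7-dimethylocta-2,7-dienyl] ether F5.
- Montmorillonite K10 (CH2Cl2, 0 °C) moves the intact E-allyl unit from O5 to C6 in a formal 1,3-shift, which gives 14.

**Step 3 (Claisen) is the second risk.** An unsubstituted allyl ether rearranges slowly, and prolonged heating with a Lewis acid could erode ee, loosen the 7-O-silyl group or leak some 8-allyl product. The fallback sets out from 2 and comes back at 6.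
- Iodination ortho to the chelated 5-OH (BnMe3N·ICl2, CaCO3, CH2Cl2–MeOH) gives (2S)-6-iodo-7,3',4'-tris-O-TBS-eriodictyol F6.
- Stille allylation (allyltributylstannane, Pd2(dba)3/AsPh3, THF, 60 °C) gives 6.

**Step 6 (dehydration) is the third risk.** It may give the tetrasubstituted silyl enol ether or a tertiary chloride beside the isopropenyl product. The fallback builds the isopropenyl group by carbonyl olefination instead. It sets out from 7 and 8 and comes back at 13.
- CuBr·SMe2-mediated opening of 7 with 8 at −78 °C gives methyl (2R)-2-hydroxy-5-methylhex-5-enoate F7.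
- TBSCl/imidazole gives methyl (2R)-2-(tert-butyldimethylsilyloxy)-5-methylhex-5-enoate F8.
- MeNH(OMe)·HCl/iPrMgCl gives (2R)-2-(tert-butyldimethylsilyloxy)-N-methoxy-N,5-dimethylhex-5-enamide F9.
- MeMgBr gives (3R)-3-(tert-butyldimethylsilyloxy)-6-methylhept-6-en-2-one F10.
- Wittig methylenation (Ph3P=CH2, THF, −78 → 0 °C) gives 13.

## Further compounds
F1 | step 7 | (5R)-5-(tert-butyldimethylsilyloxy)-2,6-dimethylhept-6-ene-1,2-diol | C=C(C)[C@H](O[Si](C)(C)C(C)(C)C)CCC(C)(O)CO
F2 | step 7 | (5R)-5-(tert-butyldimethylsilyloxy)-6-methylhept-6-en-2-one | C=C(C)[C@H](O[Si](C)(C)C(C)(C)C)CCC(C)=O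
F3 | step 7 | ethyl (2E,6R)-6-(tert-butyldimethylsilyloxy)-3,7-dimethylocta-2,7-dienoate | C=C(C)[C@H](O[Si](C)(C)C(C)(C)C)CC/C(C)=C/C(=O)OCC
F4 | step 7 | (2E,6R)-6-(tert-butyldimethylsilyloxy)-3,7-dimethylocta-2,7-dien-1-ol | C=C(C)[C@H](O[Si](C)(C)C(C)(C)C)CC/C(C)=C/CO
F5 | step 7 | (2S)-5-O-[(2E,6R)-6-(tert-butyldimethylsilyloxy)-3,7-dimethylocta-2,7-dienyl]-7,3',4'-tris-O-TBS-eriodictyol | C=C(C)[C@H](O[Si](C)(C)C(C)(C)C)CC/C(C)=C/COc1cc(O[Si](C)(C)C(C)(C)C)cc2c1C(=O)C[C@@H](c1ccc(O[Si](C)(C)C(C)(C)C)c(O[Si](C)(C)C(C)(C)C)c1)O2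
F6 | step 3 | (2S)-6-iodo-7,3',4'-tris-O-TBS-eriodictyol | O=C1C[C@@H](c2ccc(O[Si](C)(C)C(C)(C)C)c(O[Si](C)(C)C(C)(C)C)c2)Oc2cc(O[Si](C)(C)C(C)(C)C)c(I)c(O)c12
F7 | step 6 | methyl (2R)-2-hydroxy-5-methylhex-5-enoate | COC(=O)[C@H](O)CCC(C)=C
F8 | step 6 | methyl (2R)-2-(tert-butyldimethylsilyloxy)-5-methylhex-5-enoate | COC(=O)[C@H](O[Si](C)(C)C(C)(C)C)CCC(C)=C
F9 | step 6 | (2R)-2-(tert-butyldimethylsilyloxy)-N-methoxy-N,5-dimethylhex-5-enamide | CON(C)C(=O)[C@H](O[Si](C)(C)C(C)(C)C)CCC(C)=C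
F10 | step 6 | (3R)-3-(tert-butyldimethylsilyloxy)-6-methylhept-6-en-2-one | CC(=O)[C@H](O[Si](C)(C)C(C)(C)C)CCC(C)=C
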